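**Retrosynthetic overview** (tetralin locants of the target: C1 carries the pendant aryl, C2 the CH2OSO3H, C3 the CH2OH, C4 is the ring CH2, C8a is the fusion carbon next to the C8 methoxy)
1. Target 15 ⇐ 14 ⇐ 13 ⇐ 12: hydrogenolysis of three benzyl ethers, O-sulfation of the one free CH2OH (on C2), benzylation of the pendant phenol.
2. 12 ⇐ 10 + 2,6-dimethoxyphenol: the pendant ring is attached at C1 by Friedel–Crafts capture of the C1 cation (trans to C2); the C2 hydroxymethyl comes from an aldol of tetralone 8 with formaldehyde (trans to C3).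
3. 8 ⇐ aryne 6 + cyclobutanone enolate 5: C4–C4a and C1–C8a are made together by formal insertion of the aryne into the C(=O)–CH bond of the four-membered ring. This closes the saturated ring of the tetralin, the only ring made in the route (both benzene rings are bought).
4. Enabling feature: C1–C4 are a four-carbon chain tied at both ends to the adjacent arene carbons C8a/C4a. C1 is benzylic and can be a carbonyl carbon, C4 is a plain CH2 (an enolate carbon), so the chain can be one cyclobutanone with C3 on its mirror plane. The C8 methoxy next to C8a polarises the aryne so that the carbonyl carbon goes to C8a and the CH2 to C4a.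
5. Absolute configuration: enantiotopos-selective deprotonation of prochiral cyclobutanone 3 sets C3; C2 and then C1 follow by 1,2-induction.

Key step: step 3

A test reaction shows which enantiomer of the lithium amide deprotonates 3 in the sense that gives (R)-4.

**Step 1**
Reactants: 1 4-bromo-2,6-dimethoxyphenol
Product: 2 2-(benzyloxy)-5-bromo-1,3-dimethoxybenzene
Conditions: BnBr, K2CO3, DMF, rt
Reagents that add atoms: benzyl bromide, BrCc1ccccc1
Why: Williamson ether synthesis on the phenoxide, which masks the phenol for the base and acid steps and leaves the two equivalent C–H bonds between Br and OMe as the only acidic aryl positions.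

**Step 2**
Reactants: 3 3-[(benzyloxy)methyl]cyclobutan-1-one
Product: 4 (R)-({3-[(benzyloxy)methyl]cyclobut-1-en-1-yl}oxy)triethylsilane
Conditions: the enantiomer of C2-symmetric bis(1-phenylethyl)amine that gives (R)-4, n-BuLi, THF, −78 °C; TESCl then 3, −100 °C
Reagents that add atoms: chlorotriethylsilane, CC[Si](Cl)(CC)CC
Why: Enantioselective deprotonation of a prochiral 3-substituted cyclobutanone by a C2-symmetric chiral lithium amide with in situ silyl trapping, in which the base removes a proton from one of the two enantiotopic α-methylene groups and thereby makes the CH2OBn-bearing ring carbon an R stereocentre.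

**Step 3**
Reactants: 4 (R)-({3-[(benzyloxy)methyl]cyclobut-1-en-1-yl}oxy)triethylsilane, 2 2-(benzyloxy)-5-bromo-1,3-dimethoxybenzene
Product: 8 (3S)-7-(benzyloxy)-3-[(benzyloxy)methyl]-6,8-dimethoxy-3,4-dihydronaphthalen-1(2H)-one, via lithium enolate 5 (not isolated), via aryne 6 (not isolated), via ladder alkoxide 7 (not isolated)
Conditions: 4, MeLi, THF, 0 °C to rt; then 2, LiTMP (preformed), −78 to 0 °C; aq NH4Cl
Reagents that add atoms: none
Why: Proposed new method: MeLi unmasks the regio- and configurationally defined lithium enolate 5 from 4 with no proton source present, while LiTMP lithiates 2 between Br and OMe and loss of LiBr gives aryne 6; the enolate carbon adds to the aryne carbon remote from the flanking methoxy group, the aryl anion so placed next to that methoxy group adds to the strained cyclobutanone carbonyl, and ladder alkoxide 7 breaks its central C–C bond to an o-quinodimethide-type enolate that is protonated on work-up, so the aryne is formally inserted into the C(=O)–CH bond. The closest known reaction types are the acyl-alkylation of arynes with β-keto esters and the two-carbon ring expansion of cycloalkanone enolates with arynes via benzocyclobutenoxides; new here is a simple cyclobutanone enolate, for which release of the strain of two fused four-membered rings and formation of a conjugated enolate should make the fragmentation fast. The six-membered ring is closed by ring expansion: intermolecular C-arylation, 4-exo-trig carbonyl addition, then anionic fragmentation of the bond shared by the two four-membered rings. No permanent stereocentre is made: the two transient ones in 7 vanish, and the C3 stereocentre is carried over from 4 because it is β to the carbonyl and never part of an enolisable position. The step needs regioselectivity on the aryne, which the methoxy group next to one aryne carbon secures as is usual for 3-alkoxyarynes, and insertion in preference to plain α-arylation, which the aprotic medium (enolate from the silyl enol ether, hindered amide base) should favour.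

**Step 4**
Reactants: 8 (3S)-7-(benzyloxy)-3-[(benzyloxy)methyl]-6,8-dimethoxy-3,4-dihydronaphthalen-1(2H)-one
Product: 9 (2S,3S)-7-(benzyloxy)-3-[(benzyloxy)methyl]-2-(hydroxymethyl)-6,8-dimethoxy-3,4-dihydronaphthalen-1(2H)-one
Conditions: LiHMDS, THF, −78 °C; CH2O (monomer from cracked paraformaldehyde), −78 °C; AcOH, −78 °C
Reagents that add atoms: formaldehyde, C=O
Why: Aldol hydroxymethylation of the only possible ketone enolate, in which formaldehyde should add to the enolate face anti to the neighbouring C3 substituent, the 2,3-trans product also being the one favoured by equilibration of this enolisable centre.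

**Step 5**
Reactants: 9 (2S,3S)-7-(benzyloxy)-3-[(benzyloxy)methyl]-2-(hydroxymethyl)-6,8-dimethoxy-3,4-dihydronaphthalen-1(2H)-one
Product: 10 (1RS,2S,3S)-7-(benzyloxy)-3-[(benzyloxy)methyl]-2-(hydroxymethyl)-6,8-dimethoxy-1,2,3,4-tetrahydronaphthalen-1-ol (both C1 epimers)
Conditions: NaBH4, MeOH, 0 °C
Reagents that add atoms: none
Why: Borohydride reduction of the aryl ketone, where the configuration of the new carbinol carbon does not matter because C1 is ionised in the next step.

**Step 6**
Reactants: 10 (1RS,2S,3S)-7-(benzyloxy)-3-[(benzyloxy)methyl]-2-(hydroxymethyl)-6,8-dimethoxy-1,2,3,4-tetrahydronaphthalen-1-ol, 11 2,6-dimethoxyphenol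
Product: 12 4-[(1R,2S,3S)-7-(benzyloxy)-3-[(benzyloxy)methyl]-2-(hydroxymethyl)-6,8-dimethoxy-1,2,3,4-tetrahydronaphthalen-1-yl]-2,6-dimethoxyphenol
Conditions: 11 (3 equiv), TsOH·H2O (10 mol %), HFIP/CH2Cl2, 0 °C
Reagents that add atoms: none
Why: Friedel–Crafts benzylation through the C1 cation, stabilised by the ortho (C8) and para (C6) methoxy groups, in which the free phenol reacts at its para carbon and should enter anti to the C2 hydroxymethyl group, setting C1 trans to C2 as in known captures of 2-substituted tetralin-1-yl cations by arenes.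

**Step 7**
Reactants: 12 4-[(1R,2S,3S)-7-(benzyloxy)-3-[(benzyloxy)methyl]-2-(hydroxymethyl)-6,8-dimethoxy-1,2,3,4-tetrahydronaphthalen-1-yl]-2,6-dimethoxyphenol
Product: 13 [(1R,2S,3S)-7-(benzyloxy)-1-[4-(benzyloxy)-3,5-dimethoxyphenyl]-3-[(benzyloxy)methyl]-6,8-dimethoxy-1,2,3,4-tetrahydronaphthalen-2-yl]methanol
Conditions: BnBr, K2CO3, acetone, 50 °C
Reagents that add atoms: benzyl bromide, BrCc1ccccc1
Why: Williamson etherification selective for the phenol, since carbonate deprotonates the phenol but not the primary alcohol, which leaves the C2 hydroxymethyl group as the only free hydroxyl.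

**Step 8**
Reactants: 13 [(1R,2S,3S)-7-(benzyloxy)-1-[4-(benzyloxy)-3,5-dimethoxyphenyl]-3-[(benzyloxy)methyl]-6,8-dimethoxy-1,2,3,4-tetrahydronaphthalen-2-yl]methanol
Product: 14 sodium [(1R,2S,3S)-7-(benzyloxy)-1-[4-(benzyloxy)-3,5-dimethoxyphenyl]-3-[(benzyloxy)methyl]-6,8-dimethoxy-1,2,3,4-tetrahydronaphthalen-2-yl]methyl sulfate
Conditions: SO3·pyridine, DMF, rt; aq NaHCO3
Reagents that add atoms: sulfur trioxide–pyridine complex, O=S(=O)([O-])[n+]1ccccc1; sodium hydrogen carbonate, [Na+].OC([O-])=O
Why: O-Sulfation of a primary alcohol with the SO3–pyridine complex, where the single free hydroxyl fixes the site and the monoester is kept as its stable sodium salt.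

**Step 9**
Reactants: 14 sodium [(1R,2S,3S)-7-(benzyloxy)-1-[4-(benzyloxy)-3,5-dimethoxyphenyl]-3-[(benzyloxy)methyl]-6,8-dimethoxy-1,2,3,4-tetrahydronaphthalen-2-yl]methyl sulfate
Product: 15 [(1R,2S,3S)-7-hydroxy-1-(4-hydroxy-3,5-dimethoxyphenyl)-3-(hydroxymethyl)-6,8-dimethoxy-1,2,3,4-tetrahydronaphthalen-2-yl]methyl hydrogen sulfate
Conditions: H2 (1 atm), Pd/C, MeOH–H2O, rt; then HCl (1.0 equiv), 0 °C, C18 desalting, freeze-drying
Reagents that add atoms: none
Why: Hydrogenolysis of the two aryl benzyl ethers and the alkyl benzyl ether over Pd/C, to which the alkyl sulfate salt and the stereocentres are inert, followed by one equivalent of acid to give the hydrogen sulfate, which is desalted and dried cold to avoid acid-catalysed loss of the sulfate.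

**Compound list**
1 | 4-bromo-2,6-dimethoxyphenol | COc1cc(Br)cc(OC)c1O | starting material
2 | 2-(benzyloxy)-5-bromo-1,3-dimethoxybenzene | COc1cc(Br)cc(OC)c1OCc1ccccc1 | intermediate
3 | 3-[(benzyloxy)methyl]cyclobutan-1-one | O=C1CC(COCc2ccccc2)C1 | starting material
4 | (R)-({3-[(benzyloxy)methyl]cyclobut-1-en-1-yl}oxy)triethylsilane | CC[Si](CC)(CC)OC1=C[C@H](COCc2ccccc2)C1 | intermediate
5 | lithium (R)-3-[(benzyloxy)methyl]cyclobut-1-en-1-olate | [Li]OC1=C[C@H](COCc2ccccc2)C1 | intermediate
6 | 4-(benzyloxy)-3,5-dimethoxybenzyne (1,2-didehydrobenzene) | COC1=C(OCc2ccccc2)C(OC)=CC#C1 | intermediate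
7 | lithium 4-(benzyloxy)-9-[(benzyloxy)methyl]-3,5-dimethoxytricyclo[6.2.0.0(2,7)]deca-2,4,6-trien-1-olate (C1/C8 cis-fused, CH2OBn anti to the arene at C8; carbinolate carbon on the arene carbon next to OMe) | [Li]O[C@@]12C[C@@H](COCc3ccccc3)[C@@H]1c1cc(OC)c(OCc3ccccc3)c(OC)c12 | intermediate
8 | (3S)-7-(benzyloxy)-3-[(benzyloxy)methyl]-6,8-dimethoxy-3,4-dihydronaphthalen-1(2H)-one | O=C1c2c(cc(OC)c(OCc3ccccc3)c2OC)C[C@H](COCc3ccccc3)C1 | intermediate
9 | (2S,3S)-7-(benzyloxy)-3-[(benzyloxy)methyl]-2-(hydroxymethyl)-6,8-dimethoxy-3,4-dihydronaphthalen-1(2H)-one | O=C1c2c(cc(OC)c(OCc3ccccc3)c2OC)C[C@H](COCc3ccccc3)[C@H]1CO | intermediate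
10 | (1RS,2S,3S)-7-(benzyloxy)-3-[(benzyloxy)methyl]-2-(hydroxymethyl)-6,8-dimethoxy-1,2,3,4-tetrahydronaphthalen-1-ol | OC1c2c(cc(OC)c(OCc3ccccc3)c2OC)C[C@H](COCc3ccccc3)[C@H]1CO | intermediate
11 | 2,6-dimethoxyphenol | COc1cccc(OC)c1O | starting material
12 | 4-[(1R,2S,3S)-7-(benzyloxy)-3-[(benzyloxy)methyl]-2-(hydroxymethyl)-6,8-dimethoxy-1,2,3,4-tetrahydronaphthalen-1-yl]-2,6-dimethoxyphenol | COc1cc([C@@H]2c3c(cc(OC)c(OCc4ccccc4)c3OC)C[C@H](COCc4ccccc4)[C@H]2CO)cc(OC)c1O | intermediate
13 | [(1R,2S,3S)-7-(benzyloxy)-1-[4-(benzyloxy)-3,5-dimethoxyphenyl]-3-[(benzyloxy)methyl]-6,8-dimethoxy-1,2,3,4-tetrahydronaphthalen-2-yl]methanol | COc1cc([C@@H]2c3c(cc(OC)c(OCc4ccccc4)c3OC)C[C@H](COCc4ccccc4)[C@H]2CO)cc(OC)c1OCc1ccccc1 | intermediate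
14 | sodium [(1R,2S,3S)-7-(benzyloxy)-1-[4-(benzyloxy)-3,5-dimethoxyphenyl]-3-[(benzyloxy)methyl]-6,8-dimethoxy-1,2,3,4-tetrahydronaphthalen-2-yl]methyl sulfate | COc1cc([C@@H]2c3c(cc(OC)c(OCc4ccccc4)c3OC)C[C@H](COCc4ccccc4)[C@H]2COS(=O)(=O)[O-])cc(OC)c1OCc1ccccc1.[Na+] | intermediate
15 | [(1R,2S,3S)-7-hydroxy-1-(4-hydroxy-3,5-dimethoxyphenyl)-3-(hydroxymethyl)-6,8-dimethoxy-1,2,3,4-tetrahydronaphthalen-2-yl]methyl hydrogen sulfate | COc1cc([C@@H]2c3c(cc(OC)c(O)c3OC)C[C@H](CO)[C@H]2COS(=O)(=O)O)cc(OC)c1O | target

**Step count and risks**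
Total steps: 9. Longest linear sequence: 8 steps (3 → 15 through steps 2–9; the branch 1 → 15 through steps 1 and 3–9 is equally long).

Steps most likely to fail:

1. Step 3 (proposed new method). What may go wrong: proton transfer to the aryl anion before it closes onto the carbonyl, which ends in plain α-arylation; O-arylation or a second arylation of the product anion; metalation of a benzylic ether position by the amide base. Fallback with known chemistry, from 4 and 2, returning at 8: Pd-catalysed α-arylation of silyl enol ether 4 with bromide 2 (Pd(OAc)2, P(t-Bu)3, Bu3SnF, toluene, 80 °C) should give (2R,3R)-2-[4-(benzyloxy)-3,5-dimethoxyphenyl]-3-[(benzyloxy)methyl]cyclobutan-1-one F1. Baeyer–Villiger oxidation (mCPBA, NaHCO3, CH2Cl2, 0 °C) inserts oxygen on the benzylic side with retention to give (4S,5R)-5-[4-(benzyloxy)-3,5-dimethoxyphenyl]-4-[(benzyloxy)methyl]dihydrofuran-2(3H)-one F2. Ionic hydrogenolysis of the benzylic C–O bond (Et3SiH, BF3·OEt2, CH2Cl2, −20 °C) gives (S)-4-[4-(benzyloxy)-3,5-dimethoxyphenyl]-3-[(benzyloxy)methyl]butanoic acid F3. Intramolecular Friedel–Crafts acylation ((COCl)2, then SnCl4, CH2Cl2, −78 °C) closes the ring ortho to a methoxy group and gives 8. The two aryl–carbon bonds are then made in separate known steps.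

2. Step 6. What may go wrong: loss of the C2 proton from the benzylic cation (elimination to the dihydronaphthalene, which would also erase the C2 configuration), insufficient facial selectivity in the capture, and alkylation of the substrate's own arene. Fallback from 10, returning at 12, changing from free-cation capture to anchimerically assisted substitution: selective acetylation of the primary hydroxyl (AcCl, 2,4,6-collidine, CH2Cl2, −78 °C) gives [(1RS,2S,3S)-7-(benzyloxy)-3-[(benzyloxy)methyl]-1-hydroxy-6,8-dimethoxy-1,2,3,4-tetrahydronaphthalen-2-yl]methyl acetate F4. BF3·OEt2 with 11 (CH2Cl2, −40 °C) ionises C1 under participation of the acetate carbonyl (cis-fused dioxanylium ion), which holds the cation against elimination and blocks the C2 face, so the phenol must enter trans. This gives [(1R,2S,3S)-7-(benzyloxy)-3-[(benzyloxy)methyl]-1-(4-hydroxy-3,5-dimethoxyphenyl)-6,8-dimethoxy-1,2,3,4-tetrahydronaphthalen-2-yl]methyl acetate F5. K2CO3 in MeOH removes the acetate and gives 12.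

3. Step 2. What may go wrong: incomplete discrimination of the two enantiotopic methylene groups, and erosion of the enantiomeric purity by proton exchange between enolate and ketone before silylation. Fallback from 3, returning at 5, in which the stereocentre is made by catalytic hydride delivery instead of by deprotonation: LDA/TESCl (THF, −78 °C) gives racemic ({3-[(benzyloxy)methyl]cyclobut-1-en-1-yl}oxy)triethylsilane F6. Saegusa–Ito dehydrogenation (Pd(OAc)2, MeCN, rt) gives 3-[(benzyloxy)methyl]cyclobut-2-en-1-one F7. Copper hydride-catalysed enantioselective 1,4-hydrosilylation (Cu(OAc)2, DTBM-SEGPHOS of the appropriate hand, PhMe2SiH, toluene, −40 °C) delivers hydride to the β-carbon under ligand control and leaves the enolate as (R)-({3-[(benzyloxy)methyl]cyclobut-1-en-1-yl}oxy)dimethyl(phenyl)silane F8. MeLi (THF, 0 °C) converts F8 into lithium enolate 5, which enters step 3 unchanged.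

**Further compounds**
F1 | step 3 | (2R,3R)-2-[4-(benzyloxy)-3,5-dimethoxyphenyl]-3-[(benzyloxy)methyl]cyclobutan-1-one | O=C1C[C@@H](COCc2ccccc2)[C@@H]1c1cc(OC)c(OCc2ccccc2)c(OC)c1
F2 | step 3 | (4S,5R)-5-[4-(benzyloxy)-3,5-dimethoxyphenyl]-4-[(benzyloxy)methyl]dihydrofuran-2(3H)-one | O=C1C[C@@H](COCc2ccccc2)[C@@H](O1)c1cc(OC)c(OCc2ccccc2)c(OC)c1
F3 | step 3 | (S)-4-[4-(benzyloxy)-3,5-dimethoxyphenyl]-3-[(benzyloxy)methyl]butanoic acid | OC(=O)C[C@@H](COCc1ccccc1)Cc1cc(OC)c(OCc2ccccc2)c(OC)c1
F4 | step 6 | [(1RS,2S,3S)-7-(benzyloxy)-3-[(benzyloxy)methyl]-1-hydroxy-6,8-dimethoxy-1,2,3,4-tetrahydronaphthalen-2-yl]methyl acetate | OC1c2c(cc(OC)c(OCc3ccccc3)c2OC)C[C@H](COCc3ccccc3)[C@H]1COC(C)=O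
F5 | step 6 | [(1R,2S,3S)-7-(benzyloxy)-3-[(benzyloxy)methyl]-1-(4-hydroxy-3,5-dimethoxyphenyl)-6,8-dimethoxy-1,2,3,4-tetrahydronaphthalen-2-yl]methyl acetate | COc1cc([C@@H]2c3c(cc(OC)c(OCc4ccccc4)c3OC)C[C@H](COCc4ccccc4)[C@H]2COC(C)=O)cc(OC)c1O
F6 | step 2 | racemic ({3-[(benzyloxy)methyl]cyclobut-1-en-1-yl}oxy)triethylsilane | CC[Si](CC)(CC)OC1=CC(COCc2ccccc2)C1
F7 | step 2 | 3-[(benzyloxy)methyl]cyclobut-2-en-1-one | O=C1C=C(COCc2ccccc2)C1
F8 | step 2 | (R)-({3-[(benzyloxy)methyl]cyclobut-1-en-1-yl}oxy)dimethyl(phenyl)silane | C[Si](C)(c1ccccc1)OC1=C[C@H](COCc2ccccc2)C1
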